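## Retrosynthetic overview

- The target has one ring (the furan) and one stereocentre, which is (R). The last step joins a chiral ω-alkenal to a 5-vinyl-2-alkylidene-oxolane by cross-metathesis and then isomerises the adduct, redox-neutrally, to the aromatic furan.
- The oxolane block gets its ring O–C5 bond by SN2′ O-alkylation, in the domino C,O-dialkylation of methyl acetoacetate dianion with (E)-1,4-dibromobut-2-ene.
- The ω-alkenal comes from ester-to-aldehyde reduction; its chain is built by Cu-catalysed sp3–sp3 coupling of a chiral iodo ester with pent-4-enyl Grignard.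
- The stereocentre is set by C–O bond formation: an enantioselective Baeyer–Villiger oxygen insertion desymmetrises 4-butylcyclohexanone, and the lactone alkyl C–O bond is then cut with TMSI.
- Ring order: ε-lactone (made, then opened), oxolane (side branch), furan (aromatised in the final step).

Assumption: the stereocentre is (R) by CIP analysis of the given SMILES, and 4-butylcyclohexanone, 5-bromopent-1-ene, methyl acetoacetate and (E)-1,4-dibromobut-2-ene are taken as cheap catalogue chemicals.

## Route

Step 1
Reactants: 1 4-butylcyclohexanone
Product: 2 (S)-5-butyloxepan-2-one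
Conditions: Sc(OTf)3 (5 mol%), chiral N,N′-dioxide ligand (5 mol%, the antipode that gives the S lactone), m-CPBA (1.1 equiv), EtOAc, −20 °C
Reagents that add atoms: m-CPBA, OOC(=O)c1cccc(Cl)c1
Why: Catalytic asymmetric Baeyer–Villiger oxidation: the chiral Sc(III) complex holds the Criegee adduct so that only one of the two enantiotopic α-CH2 groups is antiperiplanar to the O–O bond and migrates, which inserts oxygen on one side of the carbonyl and fixes C5 as (S) (about 85–95% ee expected for 4-substituted cyclohexanones).

Step 2
Reactants: 2 (S)-5-butyloxepan-2-one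
Product: 4 methyl (S)-4-(2-iodoethyl)octanoate, via trimethylsilyl (S)-4-(2-iodoethyl)octanoate 3 (not isolated)
Conditions: TMSI (1.3 equiv), CH2Cl2, 0 °C → rt; then MeOH, rt
Reagents that add atoms: iodotrimethylsilane, C[Si](C)(C)I; methanol, CO
Why: Silyl iodide lactone cleavage: O-silylation, then SN2 attack of iodide at the primary O–CH2 carbon gives the ω-iodo silyl ester, which the HI/MeOH formed in the flask converts to the methyl ester (Fischer esterification); the stereocentre is not involved.

Step 3
Reactants: 4 methyl (S)-4-(2-iodoethyl)octanoate; 5 5-bromopent-1-ene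
Product: 7 methyl (R)-4-butylundec-10-enoate, via pent-4-en-1-ylmagnesium bromide 6 (not isolated)
Conditions: 5, Mg, THF, rt; then 4, Li2CuCl4 (3 mol%), THF/NMP, −20 → 0 °C
Reagents that add atoms: none
Why: Kochi-type Cu-catalysed sp3–sp3 coupling of a primary alkyl iodide with an alkyl Grignard reagent, which at −20 °C with NMP is much faster than addition to the methyl ester; no bond at the stereocentre changes (the descriptor becomes R only through CIP priorities).

Step 4
Reactants: 7 methyl (R)-4-butylundec-10-enoate
Product: 8 (R)-4-butylundec-10-enal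
Conditions: DIBAL-H (1.1 equiv), CH2Cl2, −78 °C; aq. Rochelle salt
Reagents that add atoms: none
Why: Partial ester reduction: the tetrahedral aluminium hemiacetal is stable at −78 °C and releases the aldehyde only on work-up; the stereocentre is γ to the carbonyl and cannot epimerise.

Step 5
Reactants: 9 methyl acetoacetate; 10 (E)-1,4-dibromobut-2-ene
Product: 13 methyl (2E)-2-(5-ethenyloxolan-2-ylidene)acetate (racemic), via dilithio acetoacetate dianion 11 (not isolated), via bromo keto ester enolate 12 (not isolated)
Conditions: LDA (2.3 equiv), THF, 0 °C; then 10, −78 → 20 °C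
Reagents that add atoms: none
Why: Domino C,O-cyclodialkylation of a 1,3-dicarbonyl dianion: SN2 γ-C-alkylation, then 5-exo SN2′ O-alkylation of the enolate forms the ring C–O bond (C-cyclisation would be a disfavoured 5-enolendo closure); the new C5 centre is racemic and is erased in step 6, and the E/Z ratio of the exocyclic alkene does not matter.

Step 6
Reactants: 8 (R)-4-butylundec-10-enal; 13 methyl (2E)-2-(5-ethenyloxolan-2-ylidene)acetate
Product: 16 methyl 2-[5-[(8R)-8-butyl-11-oxoundecyl]furan-2-yl]acetate, via cross-metathesis alkenyl oxolane 14 (not isolated), via bis-alkylidene oxolane 15 (not isolated)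
Conditions: 13 (2 equiv), Hoveyda–Grubbs II (5 mol%), CH2Cl2, 40 °C; then RuHCl(CO)(PPh3)3 (5 mol%), toluene, 80 °C; then PPTS (10 mol%), rt
Reagents that add atoms: none
Why: Proposed new method: a tandem cross-metathesis / allyl-ether-to-enol-ether isomerisation / tautomerisation that transfers a furan-2-ylacetate unit onto a terminal alkene. The Ru carbene joins 8 (type I olefin) to the allylic-ether vinyl group of 13 (type II; its push–pull trisubstituted C=C is inert). Ru–H then adds to the new C=C and β-eliminates the ring C5–H (allylic and α to oxygen) to give the conjugated enol ether 15. Two acid-mediated 1,3-proton shifts deliver the aromatic furan as an irreversible sink, which erases the racemic oxolane centre and leaves the remote (R) centre untouched. The closest known reaction types are tandem olefin metathesis/Ru–H isomerisation of allyl ethers to enol ethers and the acid isomerisation of 2-alkylidene-5-methylene-oxolanes to furans.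

## Compound list

1 | 4-butylcyclohexanone | CCCCC1CCC(=O)CC1 | starting material
2 | (S)-5-butyloxepan-2-one | CCCC[C@H]1CCC(=O)OCC1 | intermediate
3 | trimethylsilyl (S)-4-(2-iodoethyl)octanoate | CCCC[C@@H](CCC(=O)O[Si](C)(C)C)CCI | intermediate
4 | methyl (S)-4-(2-iodoethyl)octanoate | CCCC[C@@H](CCC(=O)OC)CCI | intermediate
5 | 5-bromopent-1-ene | C=CCCCBr | starting material
6 | pent-4-en-1-ylmagnesium bromide | C=CCCC[Mg]Br | intermediate
7 | methyl (R)-4-butylundec-10-enoate | CCCC[C@@H](CCC(=O)OC)CCCCCC=C | intermediate
8 | (R)-4-butylundec-10-enal | CCCC[C@@H](CCC=O)CCCCCC=C | intermediate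
9 | methyl acetoacetate (methyl 3-oxobutanoate) | COC(=O)CC(C)=O | starting material
10 | (E)-1,4-dibromobut-2-ene | BrC/C=C/CBr | starting material
11 | dilithium dianion of methyl acetoacetate | [Li+].[Li+].[CH2-]C(=O)[CH-]C(=O)OC | intermediate
12 | methyl (6E)-8-bromo-3-oxooct-6-enoate (present as its lithium enolate) | COC(=O)CC(=O)CC/C=C/CBr | intermediate
13 | methyl (2E)-2-(5-ethenyloxolan-2-ylidene)acetate (racemic at C5) | C=CC1CC/C(=C\C(=O)OC)O1 | intermediate
14 | methyl (2E)-2-[5-[(1E,8R)-8-butyl-11-oxoundec-1-en-1-yl]oxolan-2-ylidene]acetate (both C5 epimers) | CCCC[C@@H](CCC=O)CCCCC/C=C/C1CC/C(=C\C(=O)OC)O1 | intermediate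
15 | methyl (2E)-2-[5-[(8R)-8-butyl-11-oxoundecylidene]oxolan-2-ylidene]acetate | CCCC[C@@H](CCC=O)CCCCCCC=C1CC/C(=C\C(=O)OC)O1 | intermediate
16 | methyl 2-[5-[(8R)-8-butyl-11-oxoundecyl]furan-2-yl]acetate | CCCC[C@@H](CCC=O)CCCCCCCc1ccc(CC(=O)OC)o1 | target

## Step count and risks

Total steps: 6 (steps 1–4 and 6 are linear; step 5 makes the side fragment). Longest linear sequence: 5 (1 → 2 → 4 → 7 → 8 → 16).

The three steps most likely to fail:

**Step 1 (enantioselectivity).** 4-n-Alkyl cyclohexanones usually give lower ee than 4-aryl ones, and the oily lactone cannot be enriched by crystallisation. The fallback sets out from 1 and comes back at 4; it desymmetrises by enantioselective deprotonation instead of oxygen insertion. A chiral lithium amide base (lithium bis(1-phenylethyl)amide type, the antipode that gives the S enol ether; TMSCl in situ, THF, −78 °C) gives (S)-[(4-butylcyclohex-1-en-1-yl)oxy]trimethylsilane F1. Ozonolysis (O3, CH2Cl2/MeOH, −78 °C; then NaBH4) cleaves the enol ether C=C to (S)-4-(2-hydroxyethyl)octanoic acid F2. Fischer esterification (MeOH, cat. H2SO4) gives methyl (S)-4-(2-hydroxyethyl)octanoate F3, and Appel iodination (I2, PPh3, imidazole, CH2Cl2) gives 4.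

**Step 4 (over-reduction).** An unhindered methyl ester can go on to the alcohol or stay partly unreacted. The fallback sets out from 7 and comes back at 8; it goes through the alcohol instead of stopping at the hemiacetal. LiAlH4 (THF, 0 °C) gives (R)-4-butylundec-10-en-1-ol F4, and Dess–Martin periodinane (CH2Cl2, rt) oxidises it to 8.

**Step 6 (the new step).** The risks are:
- Ru–H may walk the double bond along the chain instead of into the ring.
- Ru–H may act on the free aldehyde.
- Excess 13 may isomerise before it has coupled.

The fallback uses known chemistry; it sets out from 14, isolated after the metathesis stage, and comes back at 16. Chemoselective hydrogenation of the disubstituted C=C (H2, RhCl(PPh3)3, benzene, rt) leaves the push–pull alkene and the aldehyde and gives methyl (2E)-2-[5-[(8R)-8-butyl-11-oxoundecyl]oxolan-2-ylidene]acetate F5. Oxidative aromatisation with DDQ (dioxane, 80 °C), an established way to turn 2-alkylidene-oxolanes into furan-2-ylacetates, then gives 16.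

## Further compounds

F1 | step 1 | (S)-[(4-butylcyclohex-1-en-1-yl)oxy]trimethylsilane | CCCC[C@H]1CCC(O[Si](C)(C)C)=CC1
F2 | step 1 | (S)-4-(2-hydroxyethyl)octanoic acid | CCCC[C@@H](CCC(=O)O)CCO
F3 | step 1 | methyl (S)-4-(2-hydroxyethyl)octanoate | CCCC[C@@H](CCC(=O)OC)CCO
F4 | step 4 | (R)-4-butylundec-10-en-1-ol | CCCC[C@@H](CCCO)CCCCCC=C
F5 | step 6 | methyl (2E)-2-[5-[(8R)-8-butyl-11-oxoundecyl]oxolan-2-ylidene]acetate | CCCC[C@@H](CCC=O)CCCCCCCC1CC/C(=C\C(=O)OC)O1
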